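**Remark on the chemistry.** The target has no stereocentre and no stereogenic double bond (the prenyl C=C carries two methyl groups). It is therefore achiral, and "single enantiomer" is taken to mean the single constitution given. The only stereochemical elements in the route are the E-enone of chalcone 6 and a transient racemic centre in 7.

## Retrosynthetic overview

1. The prenyl group (C5'–C1'' bond of the B ring) is attached last, by Stille coupling of the 5'-bromoisoflavone 8, so that the alkene never meets the oxidant.
2. The isoflavone core comes from a biomimetic oxidative 1,2-aryl shift of chalcone 6: the B ring moves from C-β to C-α, which makes the C3–C1' bond of the 3-aryl-4H-chromen-4-one. The same pot closes the pyranone C ring (O1–C2) and frees 7-OH and 3'-OH.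
3. Chalcone 6 comes from Claisen–Schmidt condensation of acetophenone 2 (A ring, C4, C3) with aldehyde 5 (B ring, C2).
4. Ring order: A and B rings are bought; the C ring is formed in step 5.

Key step: step 5

## Route

Step 1
Reactants: 1 1-(2,4-dihydroxy-6-methoxyphenyl)ethan-1-one
Product: 2 1-[2-methoxy-4,6-bis(methoxymethoxy)phenyl]ethan-1-one
Conditions: NaH (2.2 equiv), DMF, 0 °C; MOMCl (2.3 equiv), 0 °C to rt
Reagents that add atoms: chloromethyl methyl ether (MOMCl), COCCl
Why: Williamson O-alkylation of both phenoxides; NaH is strong enough to alkylate the hydrogen-bonded ortho-OH as well, and the near-stoichiometric base should leave the methyl ketone untouched.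

Step 2
Reactants: 3 3-bromo-4,5-dihydroxybenzaldehyde
Product: 4 3-bromo-5-hydroxy-4-methoxybenzaldehyde
Conditions: MeI (1.05 equiv), Li2CO3 (1.1 equiv), DMF, 40 °C
Reagents that add atoms: iodomethane, CI
Why: Regioselective mono-O-methylation of a catechol aldehyde; the weak base should ionise only the more acidic 4-OH (para to CHO, ortho to Br), so only that oxygen is alkylated.

Step 3
Reactants: 4 3-bromo-5-hydroxy-4-methoxybenzaldehyde
Product: 5 3-bromo-4-methoxy-5-(methoxymethoxy)benzaldehyde
Conditions: MOMCl (1.5 equiv), K2CO3 (2 equiv), acetone, rt to 50 °C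
Reagents that add atoms: chloromethyl methyl ether (MOMCl), COCCl
Why: Williamson O-alkylation of the remaining phenol; the MOM ether is stable to the hydroxide of step 4 and is removed by the acid of step 5.

Step 4
Reactants: 2 1-[2-methoxy-4,6-bis(methoxymethoxy)phenyl]ethan-1-one; 5 3-bromo-4-methoxy-5-(methoxymethoxy)benzaldehyde
Product: 6 (E)-3-[3-bromo-4-methoxy-5-(methoxymethoxy)phenyl]-1-[2-methoxy-4,6-bis(methoxymethoxy)phenyl]prop-2-en-1-one
Conditions: KOH (50% aq, excess), EtOH, rt
Reagents that add atoms: none
Why: Claisen–Schmidt condensation of a methyl ketone with a non-enolisable aldehyde; E1cB dehydration should give the thermodynamically favoured E-enone, and MOM ethers and the aryl bromide are inert to hydroxide.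

Step 5
Reactants: 6 (E)-3-[3-bromo-4-methoxy-5-(methoxymethoxy)phenyl]-1-[2-methoxy-4,6-bis(methoxymethoxy)phenyl]prop-2-en-1-one
Product: 8 3-(3-bromo-5-hydroxy-4-methoxyphenyl)-7-hydroxy-5-methoxy-4H-chromen-4-one, via rearranged dimethyl acetal 7 (not isolated)
Conditions: Tl(NO3)3·3H2O (1.2 equiv), MeOH/CH(OMe)3, rt; filter off TlNO3; then HCl (ca. 2 M, from conc. HCl) in MeOH, 60 °C
Reagents that add atoms: methanol, CO (supplies the two methoxy groups of 7, which leave again on ring closure; no reagent atom other than hydrogen remains in 8)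
Why: Biomimetic oxidative 1,2-aryl migration of a chalcone (thallium(III) nitrate oxidative rearrangement, the laboratory counterpart of the aryl shift of isoflavone synthase): Tl(III) adds to the enone at C-α with methanol at the benzylic C-β, and heterolysis of the C–Tl bond (Tl(III) to Tl(I)) drives the B ring from C-β to C-α through a bridged phenonium ion while the C-β oxocarbenium ion is trapped as the dimethyl acetal 7. Methanolic HCl should then remove the three MOM groups, and the freed 6-OH of the A ring closes the pyranone on the acetal-derived oxocarbenium carbon in a 6-exo-trig mode (O1–C2 bond), after which loss of methanol aromatises the ring to the 4-pyranone. The closest known reaction type is the Tl(III)- or iodine(III)-mediated conversion of 2'-alkoxy- and 2'-hydroxychalcones into isoflavones by way of 1,2-diaryl-3,3-dimethoxypropan-1-ones. The one stereocentre of 7 (C-α, racemic) is erased when the C2=C3 bond forms, so no stereocontrol is needed. The step needs migration of the B ring in preference to aurone or flavanone closure, A-ring migration or attack on an alkene: the para-methoxy group of the B ring stabilises the phenonium ion, the MOM cap on the ortho-oxygen blocks O-cyclisation at the chalcone stage, the di-ortho-substituted aroyl carbonyl resists the ketalisation that A-ring migration requires, the C–Br bond is inert to Tl(III), and the prenyl alkene is deliberately absent until step 6.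

Step 6
Reactants: 8 3-(3-bromo-5-hydroxy-4-methoxyphenyl)-7-hydroxy-5-methoxy-4H-chromen-4-one; 9 tributyl(3-methylbut-2-en-1-yl)stannane
Product: 10 7-hydroxy-3-[3-hydroxy-4-methoxy-5-(3-methylbut-2-en-1-yl)phenyl]-5-methoxy-4H-chromen-4-one
Conditions: Pd(PPh3)4 (10 mol %), 9 (2 equiv), degassed DMF, 100 °C
Reagents that add atoms: none
Why: Migita–Kosugi–Stille coupling under neutral conditions, which tolerate the two free phenols and the base-sensitive 4-pyranone; the η3-prenyl–palladium intermediate should reductively eliminate at its unsubstituted terminus to give the linear prenyl arene, and the only C–halogen bond is the one to be coupled.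

## Compound list

1 | 1-(2,4-dihydroxy-6-methoxyphenyl)ethan-1-one (2',4'-dihydroxy-6'-methoxyacetophenone) | CC(=O)c1c(O)cc(O)cc1OC | starting material
2 | 1-[2-methoxy-4,6-bis(methoxymethoxy)phenyl]ethan-1-one | CC(=O)c1c(OC)cc(OCOC)cc1OCOC | intermediate
3 | 3-bromo-4,5-dihydroxybenzaldehyde | O=Cc1cc(O)c(O)c(Br)c1 | starting material
4 | 3-bromo-5-hydroxy-4-methoxybenzaldehyde | COc1c(O)cc(C=O)cc1Br | intermediate
5 | 3-bromo-4-methoxy-5-(methoxymethoxy)benzaldehyde | COCOc1cc(C=O)cc(Br)c1OC | intermediate
6 | (E)-3-[3-bromo-4-methoxy-5-(methoxymethoxy)phenyl]-1-[2-methoxy-4,6-bis(methoxymethoxy)phenyl]prop-2-en-1-one | COCOc1cc(OC)c(C(=O)/C=C/c2cc(Br)c(OC)c(OCOC)c2)c(OCOC)c1 | intermediate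
7 | 2-[3-bromo-4-methoxy-5-(methoxymethoxy)phenyl]-3,3-dimethoxy-1-[2-methoxy-4,6-bis(methoxymethoxy)phenyl]propan-1-one (racemic) | COCOc1cc(OC)c(C(=O)C(C(OC)OC)c2cc(Br)c(OC)c(OCOC)c2)c(OCOC)c1 | intermediate (not isolated)
8 | 3-(3-bromo-5-hydroxy-4-methoxyphenyl)-7-hydroxy-5-methoxy-4H-chromen-4-one | COc1c(O)cc(-c2coc3cc(O)cc(OC)c3c2=O)cc1Br | intermediate
9 | tributyl(3-methylbut-2-en-1-yl)stannane (prenyltributyltin) | CCCC[Sn](CCCC)(CCCC)CC=C(C)C | starting material
10 | 7-hydroxy-3-[3-hydroxy-4-methoxy-5-(3-methylbut-2-en-1-yl)phenyl]-5-methoxy-4H-chromen-4-one | COc1c(O)cc(-c2coc3cc(O)cc(OC)c3c2=O)cc1CC=C(C)C | target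

## Step count and risk

Total step count: 6. Longest linear sequence: 5 steps (steps 2, 3, 4, 5, 6, from compound 3).

**Steps most likely to fail**

1. **Step 5 (key step).** The bromine and the flanked, twisted 4-methoxy group may lower the migratory aptitude of the B ring, so that simple α-methoxylation or A-ring migration competes. Early loss of a MOM group in the acidic oxidising medium would expose a phenol to Tl(III). Fallback, from 6 to 8: Weitz–Scheffer epoxidation of 6 (H2O2, NaOH, MeOH/THF, 0 °C to rt) should give the racemic trans-epoxide {3-[3-bromo-4-methoxy-5-(methoxymethoxy)phenyl]oxiran-2-yl}[2-methoxy-4,6-bis(methoxymethoxy)phenyl]methanone F1. BF3·OEt2 in CH2Cl2 at 0 °C should then open the benzylic C–O bond and induce the 1,2-aroyl shift known for α,β-epoxy ketones, giving 2-[3-bromo-4-methoxy-5-(methoxymethoxy)phenyl]-3-[2-methoxy-4,6-bis(methoxymethoxy)phenyl]-3-oxopropanal F2. HCl in MeOH at 60 °C removes the MOM groups and cyclodehydrates F2, and the route is rejoined at 8.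

2. **Step 6.** Coupling at the γ-terminus of the prenyl–palladium species would give the reverse-prenyl (1,1-dimethylallyl) isomer. Oxidative addition into the hindered, electron-rich C–Br bond may be slow, and the phenols may protodestannylate 9. Fallback, from 8 to 10: Stille coupling of 8 with allyltributylstannane (Pd(PPh3)4, DMF, 100 °C), where the allyl group has no regiochemical ambiguity, should give 3-[3-allyl-5-hydroxy-4-methoxyphenyl]-7-hydroxy-5-methoxy-4H-chromen-4-one F3. Olefin cross-metathesis of F3 with excess 2-methyl-2-butene (Grubbs second-generation catalyst, CH2Cl2, 40 °C) then converts the allyl group into the prenyl group and arrives at 10.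

3. **Step 2.** Regiocontrol may be lost or the catechol over-methylated, giving the 5-O-methyl isomer or the dimethyl ether. Fallback, from 3 to 5, bypassing 4: the dianion of 3 (NaH, 2.2 equiv, DMSO) should react with one equivalent of MOMCl at its more nucleophilic, less stabilised 5-phenoxide to give 3-bromo-4-hydroxy-5-(methoxymethoxy)benzaldehyde F4. The remaining, more acidic 4-OH of F4 is then methylated (MeI, K2CO3, DMF, rt) to give 5.

## Further compounds

F1 | step 5 | {3-[3-bromo-4-methoxy-5-(methoxymethoxy)phenyl]oxiran-2-yl}[2-methoxy-4,6-bis(methoxymethoxy)phenyl]methanone (trans, racemic; one enantiomer drawn) | COCOc1cc(OC)c(C(=O)[C@@H]2O[C@H]2c2cc(Br)c(OC)c(OCOC)c2)c(OCOC)c1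
F2 | step 5 | 2-[3-bromo-4-methoxy-5-(methoxymethoxy)phenyl]-3-[2-methoxy-4,6-bis(methoxymethoxy)phenyl]-3-oxopropanal (racemic) | COCOc1cc(OC)c(C(=O)C(C=O)c2cc(Br)c(OC)c(OCOC)c2)c(OCOC)c1
F3 | step 6 | 3-[3-allyl-5-hydroxy-4-methoxyphenyl]-7-hydroxy-5-methoxy-4H-chromen-4-one | COc1c(O)cc(-c2coc3cc(O)cc(OC)c3c2=O)cc1CC=C
F4 | step 2 | 3-bromo-4-hydroxy-5-(methoxymethoxy)benzaldehyde | COCOc1cc(C=O)cc(Br)c1O
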